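**Retrosynthetic overview**
1. Target ⇒ (desilylation, epimerisation at the acyl-bearing decalin carbon) ⇒ C3-acylation of a 5-(epoxycyclohexyl)-4-hydroxy-2-pyridone with a trans-decalin carboxylic acid.
2. Key step: the pyridone ring is made by ring expansion, a nitrogen-atom insertion with a 1,2 C→N shift into a 4-substituted cyclopentane-1,3-dione (five-membered carbocycle → six-membered azacycle).
3. The dione comes from an aldol of the 3-methoxycyclopentenone enolate with (R)-4-silyloxycyclohexenone (from desymmetrised 4-hydroxycyclohexanone), then anti-epoxidation and enol-ether hydrolysis.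
4. The decalin acid comes from a copper-catalysed asymmetric conjugate addition (methyl stereocentre), cross-metathesis/Wittig chain building, an intramolecular [4+2] closure as a supporting step, and Takai olefination.
5. Ring order: cyclohexane (present from the start) → cyclopentanedione appended → ring-expanded to the pyridone; decalin rings A and B are closed together in the parallel branch; the fragments are joined last.

Assumption: the ligand enantiomer in step 1 and the amide-base enantiomer in step 9 are those expected to give the stated configurations; if a pilot run shows the opposite sense, the mirror-image reagent (also commercial) is used. TBS = tert-butyldimethylsilyl.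

**Step 1**
Reactants: 1 methyl (E)-but-2-enoate; 2 but-3-en-1-ylmagnesium bromide
Product: 3 methyl (3S)-3-methylhept-6-enoate
Conditions: CuBr·SMe2 (5 mol %), (R)-1-[(SP)-2-(diphenylphosphino)ferrocenyl]ethyldicyclohexylphosphine (6 mol %), t-BuOMe, −75 °C; aq. NH4Cl
Reagents that add atoms: none
Why: Copper-catalysed asymmetric conjugate addition of a Grignard reagent to an enoate (Feringa type); the ferrocenyl diphosphine–CuBr complex delivers the alkyl group to one face of the crotonate and sets C3, the later C7 methyl stereocentre of the decalin, in about 95 % ee.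

**Step 2**
Reactants: 3 methyl (3S)-3-methylhept-6-enoate; 4 2-methylprop-2-enal
Product: 6 1-tert-butyl 10-methyl (2E,4E,8S)-4,8-dimethyldeca-2,4-dienedioate, via enal 5 (not isolated)
Conditions: 4 (5 equiv), second-generation Grubbs catalyst (3 mol %), CH2Cl2, 40 °C; evaporate; Ph3P=CHCO2t-Bu, CH2Cl2, rt
Reagents that add atoms: tert-butyl 2-(triphenyl-λ5-phosphanylidene)acetate, CC(C)(C)OC(=O)C=P(c1ccccc1)(c1ccccc1)c1ccccc1
Why: Olefin cross-metathesis of the terminal alkene with methacrolein is E-selective, and the enal is extended in the same flask by a Wittig reaction with a stabilised ylide to the (2E,4E)-dienoate.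

**Step 3**
Reactants: 6 1-tert-butyl 10-methyl (2E,4E,8S)-4,8-dimethyldeca-2,4-dienedioate
Product: 7 tert-butyl (2E,4E,8S)-4,8-dimethyl-10-oxodeca-2,4-dienoate
Conditions: i-Bu2AlH (1.05 equiv), CH2Cl2, −78 °C; MeOH, aq. potassium sodium tartrate
Reagents that add atoms: none
Why: Partial ester reduction with i-Bu2AlH stops at the aldehyde through the tetrahedral aluminate at −78 °C; the saturated methyl ester reacts far faster than the conjugated, hindered tert-butyl dienoate.

**Step 4**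
Reactants: 7 tert-butyl (2E,4E,8S)-4,8-dimethyl-10-oxodeca-2,4-dienoate
Product: 8 tert-butyl (2E,4E,8S,10E)-4,8-dimethyl-12-oxododeca-2,4,10-trienoate
Conditions: Ph3P=CHCHO (1.3 equiv), toluene, 80 °C
Reagents that add atoms: 2-(triphenyl-λ5-phosphanylidene)acetaldehyde, O=CC=P(c1ccccc1)(c1ccccc1)c1ccccc1
Why: Wittig olefination with the stabilised formylmethylene ylide gives the (E)-enal that serves as the dienophile.

**Step 5**
Reactants: 8 tert-butyl (2E,4E,8S,10E)-4,8-dimethyl-12-oxododeca-2,4,10-trienoate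
Product: 9 tert-butyl (1R,2S,4aS,7S,8aS)-1-formyl-4,7-dimethyl-1,2,4a,5,6,7,8,8a-octahydronaphthalene-2-carboxylate
Conditions: Me2AlCl (30 mol %), CH2Cl2, −40 → 0 °C
Reagents that add atoms: none
Why: Lewis-acid-catalysed intramolecular Diels–Alder reaction; the formyl-endo transition state with a chair-like tether and equatorial C7 methyl gives the trans-fused decalin and sets C1, C4a and C8a, while C2 is formed cis to C1 (the kinetic epimer, corrected in step 16).

**Step 6**
Reactants: 9 tert-butyl (1R,2S,4aS,7S,8aS)-1-formyl-4,7-dimethyl-1,2,4a,5,6,7,8,8a-octahydronaphthalene-2-carboxylate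
Product: 10 tert-butyl (1R,2R,4aS,7S,8aR)-4,7-dimethyl-1-[(E)-prop-1-en-1-yl]-1,2,4a,5,6,7,8,8a-octahydronaphthalene-2-carboxylate
Conditions: CrCl2 (8 equiv), 1,1-diiodoethane (2 equiv), THF, rt
Reagents that add atoms: 1,1-diiodoethane, CC(I)I
Why: Takai–Utimoto olefination (geminal dichromium reagent) converts the aldehyde chemoselectively into the (E)-propenyl group and leaves the ester and C1 untouched.

**Step 7**
Reactants: 10 tert-butyl (1R,2R,4aS,7S,8aR)-4,7-dimethyl-1-[(E)-prop-1-en-1-yl]-1,2,4a,5,6,7,8,8a-octahydronaphthalene-2-carboxylate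
Product: 11 (1R,2R,4aS,7S,8aR)-4,7-dimethyl-1-[(E)-prop-1-en-1-yl]-1,2,4a,5,6,7,8,8a-octahydronaphthalene-2-carboxylic acid
Conditions: 85 % aq. H3PO4, toluene, rt
Reagents that add atoms: none
Why: Acid-mediated tert-butyl ester cleavage by loss of isobutene frees the acid without base, so C2 is not touched and the β,γ-alkene does not migrate.

**Step 8**
Reactants: 12 4-hydroxycyclohexan-1-one
Product: 13 4-(tert-butyldimethylsilyloxy)cyclohexan-1-one
Conditions: TBSCl, imidazole, DMF, rt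
Reagents that add atoms: tert-butyldimethylsilyl chloride, CC(C)(C)[Si](C)(C)Cl
Why: Standard silyl ether formation protects the secondary alcohol for the whole route.

**Step 9**
Reactants: 13 4-(tert-butyldimethylsilyloxy)cyclohexan-1-one
Product: 15 tert-butyldimethyl{[(1R)-4-(trimethylsilyloxy)cyclohex-3-en-1-yl]oxy}silane, via lithium enolate 14 (not isolated)
Conditions: (S,S)-bis(1-phenylethyl)amine, n-BuLi, LiCl, THF, −78 °C; Me3SiCl (in-situ quench)
Reagents that add atoms: chlorotrimethylsilane, C[Si](C)(C)Cl; lithium (S,S)-bis(1-phenylethyl)amide (lithium of 14), C[C@H](N([Li])[C@@H](C)c1ccccc1)c1ccccc1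
Why: Enantioselective deprotonation of the prochiral ketone with a chiral lithium amide (Simpkins–Koga desymmetrisation) with silyl trapping distinguishes the enantiotopic α-methylene groups and fixes the silyloxy carbon as R (about 90 % ee; the minor antipode is removed later as a diastereomer).

**Step 10**
Reactants: 15 tert-butyldimethyl{[(1R)-4-(trimethylsilyloxy)cyclohex-3-en-1-yl]oxy}silane
Product: 16 (4R)-4-(tert-butyldimethylsilyloxy)cyclohex-2-en-1-one
Conditions: Pd(OAc)2 (1.05 equiv), MeCN, rt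
Reagents that add atoms: none
Why: Saegusa–Ito oxidation; the palladium enolate formed from the silyl enol ether undergoes β-hydride elimination to give the enone on the side fixed in step 9.

**Step 11**
Reactants: 17 3-methoxycyclopent-2-en-1-one; 16 (4R)-4-(tert-butyldimethylsilyloxy)cyclohex-2-en-1-one
Product: 20 5-[(1S,4R)-1,4-bis(tert-butyldimethylsilyloxy)cyclohex-2-en-1-yl]-3-methoxycyclopent-2-en-1-one, via lithium enolate 18 (not isolated), via lithium alkoxide 19 (not isolated)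
Conditions: 17, LiN(i-Pr)2, THF, −78 °C; 16, −78 °C; TBSOTf, −78 → −40 °C
Reagents that add atoms: lithium diisopropylamide (lithium of 18 and 19), [Li]N(C(C)C)C(C)C; tert-butyldimethylsilyl trifluoromethanesulfonate, CC(C)(C)[Si](C)(C)OS(=O)(=O)C(F)(F)F
Why: Stork–Danheiser α′-lithiation of the vinylogous ester and kinetic 1,2-addition (aldol) to the enone; the enolate attacks axially, anti to the pseudoaxial 4-silyloxy group, so the new C–C bond at C1 is trans and the C1–O bond cis to the C4–O bond (expected about 5:1), and immediate O-silylation blocks retro-aldol and 1,4-equilibration (the cyclopentenone C5 epimers converge in step 14).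

**Step 12**
Reactants: 20 5-[(1S,4R)-1,4-bis(tert-butyldimethylsilyloxy)cyclohex-2-en-1-yl]-3-methoxycyclopent-2-en-1-one
Product: 21 5-[(1R,2S,3R,4R)-1,4-bis(tert-butyldimethylsilyloxy)-2,3-epoxycyclohexyl]-3-methoxycyclopent-2-en-1-one
Conditions: mCPBA, CH2Cl2, 0 °C → rt
Reagents that add atoms: 3-chloroperoxybenzoic acid, OOC(=O)c1cccc(Cl)c1
Why: Prilezhaev epoxidation of the only non-conjugated alkene from the face opposite both allylic silyloxy groups sets the two epoxide carbons (epoxide trans to both oxygens); the push–pull enol-ether alkene is much less reactive.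

**Step 13**
Reactants: 21 5-[(1R,2S,3R,4R)-1,4-bis(tert-butyldimethylsilyloxy)-2,3-epoxycyclohexyl]-3-methoxycyclopent-2-en-1-one
Product: 22 4-[(1R,2S,3R,4R)-1,4-bis(tert-butyldimethylsilyloxy)-2,3-epoxycyclohexyl]cyclopentane-1,3-dione
Conditions: aq. HCl (1 mol/L), THF, 0 °C → rt
Reagents that add atoms: water, O
Why: Acid hydrolysis of the vinylogous ester (addition–elimination of water) gives the 1,3-dione; the epoxide flanked by two silyloxy carbons opens slowly, and any loss of the secondary silyl ether is repaired by the excess silyl triflate in step 14.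

**Step 14**
Reactants: 22 4-[(1R,2S,3R,4R)-1,4-bis(tert-butyldimethylsilyloxy)-2,3-epoxycyclohexyl]cyclopentane-1,3-dione
Product: 25 5-[(1R,2S,3R,4R)-1,4-bis(tert-butyldimethylsilyloxy)-2,3-epoxycyclohexyl]-4-hydroxypyridin-2(1H)-one, via bis-silyl dienol ether 23 (not isolated), via 2,4-bis(silyloxy)pyridine 24 (not isolated)
Conditions: TBSOTf (3 equiv), Et3N (4 equiv), CH2Cl2, 0 °C; then (diacetoxyiodo)benzene (2.5 equiv), H2NCO2NH4 (4 equiv), MeOH, 0 °C → rt
Reagents that add atoms: ammonium carbamate (nitrogen of 24 and 25), NC(=O)[O-].[NH4+]; tert-butyldimethylsilyl trifluoromethanesulfonate (silyl groups of 23 and 24 only), CC(C)(C)[Si](C)(C)OS(=O)(=O)C(F)(F)F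
Why: Proposed new method: double O-silylation gives a common 1,3-bis(silyloxy)allyl cation that loses the less hindered ring CH2 proton, locking the dione as the 1,3-bis(silyloxy)cyclopentadiene with the substituted carbon sp3; the electrophilic iodonitrene from (diacetoxyiodo)benzene and ammonia then aminates the terminal enol-ether carbon (Chan-diene-type selectivity) and the α-(iodanylamino) oxocarbenium undergoes a Beckmann/Stieglitz-like 1,2-shift of the carbonyl carbon from carbon to nitrogen with loss of iodobenzene, which inserts N between C=O and CH2, aromatises to the bis(silyloxy)pyridine and is unmasked by methanol to the 4-hydroxy-2-pyridone (no stereocentre is formed and the unassigned dione stereocentre disappears); closest known reaction type: oxidative amination (nitrogen-atom insertion) of cyclopentenone silyl enol ethers to 2-pyridones and of indenes to isoquinolines, not yet shown for cyclic 1,3-diones.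

**Step 15**
Reactants: 11 (1R,2R,4aS,7S,8aR)-4,7-dimethyl-1-[(E)-prop-1-en-1-yl]-1,2,4a,5,6,7,8,8a-octahydronaphthalene-2-carboxylic acid; 25 5-[(1R,2S,3R,4R)-1,4-bis(tert-butyldimethylsilyloxy)-2,3-epoxycyclohexyl]-4-hydroxypyridin-2(1H)-one
Product: 27 5-[(1R,2S,3R,4R)-1,4-bis(tert-butyldimethylsilyloxy)-2,3-epoxycyclohexyl]-3-{[(1R,2R,4aS,7S,8aR)-4,7-dimethyl-1-[(E)-prop-1-en-1-yl]-1,2,4a,5,6,7,8,8a-octahydronaphthalen-2-yl]carbonyl}-4-hydroxypyridin-2(1H)-one, via O-acyl pyridone 26 (not isolated)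
Conditions: N,N′-dicyclohexylcarbodiimide, DMAP (1.2 equiv), CH2Cl2, 0 °C → rt, then 40 °C
Reagents that add atoms: none
Why: Steglich activation gives the 4-O-acyl pyridone, which DMAP transfers to C3 (Fries-type O→C acyl migration, as used for tetramic acids and 4-hydroxypyrones); the C-acyl product is held by the chelated hydrogen bond and the decalin C2 is carried through as the kinetic epimer.

**Step 16**
Reactants: 27 (the C2-epimeric acyl pyridone)
Product: 28 5-[(1R,2S,3R,4R)-1,4-bis(tert-butyldimethylsilyloxy)-2,3-epoxycyclohexyl]-3-{[(1R,2S,4aS,7S,8aR)-4,7-dimethyl-1-[(E)-prop-1-en-1-yl]-1,2,4a,5,6,7,8,8a-octahydronaphthalen-2-yl]carbonyl}-4-hydroxypyridin-2(1H)-one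
Conditions: KOt-Bu (3 equiv), t-BuOH–THF, rt; aq. NH4Cl
Reagents that add atoms: none
Why: Base-mediated epimerisation through the side-chain dienolate puts the acyl group equatorial and trans to the propenyl group under thermodynamic control (the C2 inversion that links the 8-epi and natural series of this decalin family); the silyl ethers shut off Payne and retro-aldol pathways.

**Step 17**
Reactants: 28 (bis-silyl ether with natural decalin configuration)
Product: 29 4-hydroxy-5-[(1R,2S,3S,4R)-2,3-epoxy-1,4-dihydroxycyclohexyl]-3-{[(1R,2S,4aS,7S,8aR)-4,7-dimethyl-1-[(E)-prop-1-en-1-yl]-1,2,4a,5,6,7,8,8a-octahydronaphthalen-2-yl]carbonyl}pyridin-2(1H)-one (CNP0494338.1)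
Conditions: HF·pyridine, pyridine, THF, 0 °C → rt
Reagents that add atoms: none
Why: Fluoride-mediated cleavage of both silyl ethers under buffered, non-basic conditions liberates the diol without Payne rearrangement or epoxide opening.

**Compound list**
1 | methyl (E)-but-2-enoate | C/C=C/C(=O)OC | starting material
2 | but-3-en-1-ylmagnesium bromide | C=CCC[Mg]Br | starting material
3 | methyl (3S)-3-methylhept-6-enoate | COC(=O)C[C@@H](C)CCC=C | intermediate
4 | 2-methylprop-2-enal (methacrolein) | CC(=C)C=O | starting material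
5 | methyl (3S,6E)-3,7-dimethyl-8-oxooct-6-enoate | COC(=O)C[C@@H](C)CC/C=C(\C)C=O | intermediate
6 | 1-tert-butyl 10-methyl (2E,4E,8S)-4,8-dimethyldeca-2,4-dienedioate | COC(=O)C[C@@H](C)CC/C=C(\C)/C=C/C(=O)OC(C)(C)C | intermediate
7 | tert-butyl (2E,4E,8S)-4,8-dimethyl-10-oxodeca-2,4-dienoate | O=CC[C@@H](C)CC/C=C(\C)/C=C/C(=O)OC(C)(C)C | intermediate
8 | tert-butyl (2E,4E,8S,10E)-4,8-dimethyl-12-oxododeca-2,4,10-trienoate | O=C/C=C/C[C@@H](C)CC/C=C(\C)/C=C/C(=O)OC(C)(C)C | intermediate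
9 | tert-butyl (1R,2S,4aS,7S,8aS)-1-formyl-4,7-dimethyl-1,2,4a,5,6,7,8,8a-octahydronaphthalene-2-carboxylate | O=C[C@@H]1[C@H]2C[C@@H](C)CC[C@@H]2C(C)=C[C@@H]1C(=O)OC(C)(C)C | intermediate
10 | tert-butyl (1R,2R,4aS,7S,8aR)-4,7-dimethyl-1-[(E)-prop-1-en-1-yl]-1,2,4a,5,6,7,8,8a-octahydronaphthalene-2-carboxylate | C/C=C/[C@@H]1[C@H]2C[C@@H](C)CC[C@@H]2C(C)=C[C@@H]1C(=O)OC(C)(C)C | intermediate
11 | (1R,2R,4aS,7S,8aR)-4,7-dimethyl-1-[(E)-prop-1-en-1-yl]-1,2,4a,5,6,7,8,8a-octahydronaphthalene-2-carboxylic acid | C/C=C/[C@@H]1[C@H]2C[C@@H](C)CC[C@@H]2C(C)=C[C@@H]1C(=O)O | intermediate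
12 | 4-hydroxycyclohexan-1-one | O=C1CCC(O)CC1 | starting material
13 | 4-(tert-butyldimethylsilyloxy)cyclohexan-1-one | O=C1CCC(O[Si](C)(C)C(C)(C)C)CC1 | intermediate
14 | lithium (4R)-4-(tert-butyldimethylsilyloxy)cyclohex-1-en-1-olate | [Li]OC1=CC[C@H](O[Si](C)(C)C(C)(C)C)CC1 | intermediate
15 | tert-butyldimethyl{[(1R)-4-(trimethylsilyloxy)cyclohex-3-en-1-yl]oxy}silane | C[Si](C)(C)OC1=CC[C@H](O[Si](C)(C)C(C)(C)C)CC1 | intermediate
16 | (4R)-4-(tert-butyldimethylsilyloxy)cyclohex-2-en-1-one | O=C1CC[C@@H](O[Si](C)(C)C(C)(C)C)C=C1 | intermediate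
17 | 3-methoxycyclopent-2-en-1-one | COC1=CC(=O)CC1 | starting material
18 | lithium 4-methoxycyclopenta-1,3-dien-1-olate (α′-enolate of 17) | COC1=CC(O[Li])=CC1 | intermediate
19 | lithium (1S,4R)-4-(tert-butyldimethylsilyloxy)-1-(4-methoxy-2-oxocyclopent-3-en-1-yl)cyclohex-2-en-1-olate (epimers at the cyclopentenone carbon) | COC1=CC(=O)C(C1)[C@]2([O-])CC[C@@H](O[Si](C)(C)C(C)(C)C)C=C2.[Li+] | intermediate
20 | 5-[(1S,4R)-1,4-bis(tert-butyldimethylsilyloxy)cyclohex-2-en-1-yl]-3-methoxycyclopent-2-en-1-one (epimers at cyclopentenone C5; silyloxy groups cis) | COC1=CC(=O)C(C1)[C@]2(O[Si](C)(C)C(C)(C)C)CC[C@@H](O[Si](C)(C)C(C)(C)C)C=C2 | intermediate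
21 | 5-[(1R,2S,3R,4R)-1,4-bis(tert-butyldimethylsilyloxy)-2,3-epoxycyclohexyl]-3-methoxycyclopent-2-en-1-one (epoxide trans to both silyloxy groups) | COC1=CC(=O)C(C1)[C@]2(O[Si](C)(C)C(C)(C)C)CC[C@@H](O[Si](C)(C)C(C)(C)C)[C@@H]3O[C@@H]32 | intermediate
22 | 4-[(1R,2S,3R,4R)-1,4-bis(tert-butyldimethylsilyloxy)-2,3-epoxycyclohexyl]cyclopentane-1,3-dione | O=C1CC(=O)C(C1)[C@]2(O[Si](C)(C)C(C)(C)C)CC[C@@H](O[Si](C)(C)C(C)(C)C)[C@@H]3O[C@@H]32 | intermediate
23 | 5-[(1R,2S,3R,4R)-1,4-bis(tert-butyldimethylsilyloxy)-2,3-epoxycyclohexyl]-1,3-bis(tert-butyldimethylsilyloxy)cyclopenta-1,3-diene | CC(C)(C)[Si](C)(C)OC1=CC(C(O[Si](C)(C)C(C)(C)C)=C1)[C@]2(O[Si](C)(C)C(C)(C)C)CC[C@@H](O[Si](C)(C)C(C)(C)C)[C@@H]3O[C@@H]32 | intermediate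
24 | 5-[(1R,2S,3R,4R)-1,4-bis(tert-butyldimethylsilyloxy)-2,3-epoxycyclohexyl]-2,4-bis(tert-butyldimethylsilyloxy)pyridine | CC(C)(C)[Si](C)(C)Oc1cc(O[Si](C)(C)C(C)(C)C)c(cn1)[C@]2(O[Si](C)(C)C(C)(C)C)CC[C@@H](O[Si](C)(C)C(C)(C)C)[C@@H]3O[C@@H]32 | intermediate
25 | 5-[(1R,2S,3R,4R)-1,4-bis(tert-butyldimethylsilyloxy)-2,3-epoxycyclohexyl]-4-hydroxypyridin-2(1H)-one | O=c1cc(O)c(c[nH]1)[C@]2(O[Si](C)(C)C(C)(C)C)CC[C@@H](O[Si](C)(C)C(C)(C)C)[C@@H]3O[C@@H]32 | intermediate
26 | 5-[(1R,2S,3R,4R)-1,4-bis(tert-butyldimethylsilyloxy)-2,3-epoxycyclohexyl]-2-oxo-1,2-dihydropyridin-4-yl (1R,2R,4aS,7S,8aR)-4,7-dimethyl-1-[(E)-prop-1-en-1-yl]-1,2,4a,5,6,7,8,8a-octahydronaphthalene-2-carboxylate | C/C=C/[C@@H]1[C@H]2C[C@@H](C)CC[C@@H]2C(C)=C[C@@H]1C(=O)Oc1cc(=O)[nH]cc1[C@]2(O[Si](C)(C)C(C)(C)C)CC[C@@H](O[Si](C)(C)C(C)(C)C)[C@@H]3O[C@@H]32 | intermediate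
27 | 5-[(1R,2S,3R,4R)-1,4-bis(tert-butyldimethylsilyloxy)-2,3-epoxycyclohexyl]-3-{[(1R,2R,4aS,7S,8aR)-4,7-dimethyl-1-[(E)-prop-1-en-1-yl]-1,2,4a,5,6,7,8,8a-octahydronaphthalen-2-yl]carbonyl}-4-hydroxypyridin-2(1H)-one | C/C=C/[C@@H]1[C@H]2C[C@@H](C)CC[C@@H]2C(C)=C[C@@H]1C(=O)c1c(O)c([C@]2(O[Si](C)(C)C(C)(C)C)CC[C@@H](O[Si](C)(C)C(C)(C)C)[C@@H]3O[C@@H]32)c[nH]c1=O | intermediate
28 | 5-[(1R,2S,3R,4R)-1,4-bis(tert-butyldimethylsilyloxy)-2,3-epoxycyclohexyl]-3-{[(1R,2S,4aS,7S,8aR)-4,7-dimethyl-1-[(E)-prop-1-en-1-yl]-1,2,4a,5,6,7,8,8a-octahydronaphthalen-2-yl]carbonyl}-4-hydroxypyridin-2(1H)-one | C/C=C/[C@@H]1[C@H]2C[C@@H](C)CC[C@@H]2C(C)=C[C@H]1C(=O)c1c(O)c([C@]2(O[Si](C)(C)C(C)(C)C)CC[C@@H](O[Si](C)(C)C(C)(C)C)[C@@H]3O[C@@H]32)c[nH]c1=O | intermediate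
29 | 4-hydroxy-5-[(1R,2S,3S,4R)-2,3-epoxy-1,4-dihydroxycyclohexyl]-3-{[(1R,2S,4aS,7S,8aR)-4,7-dimethyl-1-[(E)-prop-1-en-1-yl]-1,2,4a,5,6,7,8,8a-octahydronaphthalen-2-yl]carbonyl}pyridin-2(1H)-one | C/C=C/[C@@H]1[C@H]2C[C@@H](C)CC[C@@H]2C(C)=C[C@H]1C(=O)c1c(O)c([C@]2(O)CC[C@@H](O)[C@@H]3O[C@@H]32)c[nH]c1=O | target

**Totals**
Total step count: 17. Longest linear sequence: 10 steps (steps 8–17 from 12; equally steps 1–7 then 15–17 from 1).

**Three steps most likely to fail**

Step 14 (the proposed nitrogen insertion). Likely failure modes are amination at the carbon between the two oxygens, insertion next to the substituted carbon (6-substituted pyridone), and loss of the dienol silyl ethers in methanol before nitrogen transfer. The fallback uses known pyridyl-lithium chemistry, sets out from enone 16 and comes back at pyridone 25. Commercial pyridine-2,4-diol (Oc1ccnc(O)c1) is O-benzylated (BnBr, Ag2CO3, toluene, 80 °C) to 2,4-bis(benzyloxy)pyridine F1 and brominated (NBS, MeCN) to 5-bromo-2,4-bis(benzyloxy)pyridine F2. Bromine–lithium exchange (n-BuLi, THF, −78 °C) gives 5-lithio-2,4-bis(benzyloxy)pyridine F3, which adds 1,2 to 16 anti to the silyloxy group to give the lithium alkoxide F4, silylated in the same flask (TBSOTf) to the bis-silyl ether F5. mCPBA epoxidises anti to both silyloxy groups (the 2-alkoxypyridine nitrogen is a poor nucleophile) to give the epoxide F6, and hydrogenolysis (H2, Pd/C, EtOAc) removes both benzyl groups to give 25.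

Step 15 (C3 acylation of a hindered, unprotected hydroxypyridone with an α-branched acid). O-acylation may stall or the acyl group may not migrate to carbon. The fallback changes the bond-forming event to an aryl-lithium/aldehyde addition, sets out from ester 10 and pyridone 25 and comes back at 27. Ester 10 is reduced (LiAlH4, Et2O, 0 °C) to the primary alcohol F7 and oxidised (Dess–Martin periodinane) to the aldehyde F8. Pyridone 25 is brominated at C3 (NBS, DMF, 0 °C) to the 3-bromopyridone F9; MeLi (2 equiv) then t-BuLi (2 equiv) at −78 °C give the trilithio species F10, which adds to F8 to give the carbinol F11 (both configurations at the carbinol carbon). Oxidation (Dess–Martin periodinane) gives 27.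

Step 5 (intramolecular Diels–Alder reaction with an ester-deactivated diene). The diene may be too electron-poor for the Lewis-acid-activated enal, or the trans/cis ring-fusion ratio may be poor. The fallback reverses the electronic pairing, sets out from trienal 8 and comes back at 10. The Takai–Utimoto reaction is run first on 8 (CrCl2, 1,1-diiodoethane, THF) to give the tetraene ester F12, which is cyclised in the inverse sense (the dienoate as the 4π unit, the terminal diene as the 2π unit; Me2AlCl or toluene at 150 °C with BHT), the pairing used in the biosynthesis of this decalin, to give 10 directly.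

**Further compounds**
F1 | step 14 | 2,4-bis(benzyloxy)pyridine | c1ccccc1COc1ccnc(OCc2ccccc2)c1
F2 | step 14 | 5-bromo-2,4-bis(benzyloxy)pyridine | Brc1cnc(OCc2ccccc2)cc1OCc1ccccc1
F3 | step 14 | 5-lithio-2,4-bis(benzyloxy)pyridine | [Li]c1cnc(OCc2ccccc2)cc1OCc1ccccc1
F4 | step 14 | lithium (1S,4R)-1-[4,6-bis(benzyloxy)pyridin-3-yl]-4-(tert-butyldimethylsilyloxy)cyclohex-2-en-1-olate | c1ccccc1COc1cc(OCc2ccccc2)c(cn1)[C@]3([O-])CC[C@@H](O[Si](C)(C)C(C)(C)C)C=C3.[Li+]
F5 | step 14 | 2,4-bis(benzyloxy)-5-[(1S,4R)-1,4-bis(tert-butyldimethylsilyloxy)cyclohex-2-en-1-yl]pyridine | c1ccccc1COc1cc(OCc2ccccc2)c(cn1)[C@]3(O[Si](C)(C)C(C)(C)C)CC[C@@H](O[Si](C)(C)C(C)(C)C)C=C3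
F6 | step 14 | 2,4-bis(benzyloxy)-5-[(1R,2S,3R,4R)-1,4-bis(tert-butyldimethylsilyloxy)-2,3-epoxycyclohexyl]pyridine | c1ccccc1COc1cc(OCc2ccccc2)c(cn1)[C@]3(O[Si](C)(C)C(C)(C)C)CC[C@@H](O[Si](C)(C)C(C)(C)C)[C@@H]4O[C@@H]43
F7 | step 15 | {(1R,2R,4aS,7S,8aR)-4,7-dimethyl-1-[(E)-prop-1-en-1-yl]-1,2,4a,5,6,7,8,8a-octahydronaphthalen-2-yl}methanol | C/C=C/[C@@H]1[C@H]2C[C@@H](C)CC[C@@H]2C(C)=C[C@@H]1CO
F8 | step 15 | (1R,2R,4aS,7S,8aR)-4,7-dimethyl-1-[(E)-prop-1-en-1-yl]-1,2,4a,5,6,7,8,8a-octahydronaphthalene-2-carbaldehyde | C/C=C/[C@@H]1[C@H]2C[C@@H](C)CC[C@@H]2C(C)=C[C@@H]1C=O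
F9 | step 15 | 5-[(1R,2S,3R,4R)-1,4-bis(tert-butyldimethylsilyloxy)-2,3-epoxycyclohexyl]-3-bromo-4-hydroxypyridin-2(1H)-one | O=c1[nH]cc(c(O)c1Br)[C@]2(O[Si](C)(C)C(C)(C)C)CC[C@@H](O[Si](C)(C)C(C)(C)C)[C@@H]3O[C@@H]32
F10 | step 15 | dilithium 5-[(1R,2S,3R,4R)-1,4-bis(tert-butyldimethylsilyloxy)-2,3-epoxycyclohexyl]-3-lithiopyridine-2,4-diolate | [Li]Oc1ncc(c(O[Li])c1[Li])[C@]2(O[Si](C)(C)C(C)(C)C)CC[C@@H](O[Si](C)(C)C(C)(C)C)[C@@H]3O[C@@H]32
F11 | step 15 | 5-[(1R,2S,3R,4R)-1,4-bis(tert-butyldimethylsilyloxy)-2,3-epoxycyclohexyl]-3-{[(1R,2R,4aS,7S,8aR)-4,7-dimethyl-1-[(E)-prop-1-en-1-yl]-1,2,4a,5,6,7,8,8a-octahydronaphthalen-2-yl](hydroxy)methyl}-4-hydroxypyridin-2(1H)-one | C/C=C/[C@@H]1[C@H]2C[C@@H](C)CC[C@@H]2C(C)=C[C@@H]1C(O)c1c(O)c([C@]2(O[Si](C)(C)C(C)(C)C)CC[C@@H](O[Si](C)(C)C(C)(C)C)[C@@H]3O[C@@H]32)c[nH]c1=O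
F12 | step 5 | tert-butyl (2E,4E,8S,10E,12E)-4,8-dimethyltetradeca-2,4,10,12-tetraenoate | C/C=C/C=C/C[C@@H](C)CC/C=C(\C)/C=C/C(=O)OC(C)(C)C
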